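## Plan

- **Cuts.** After the five benzyl ethers and the boron precursor of the carbinol are stripped back, two C–C bonds of the C6 side chain are cut together: the CH2–CH(OH) bond to the 4-hydroxybenzyl group and the aryl–CH bond to the resorcinol ring. This leaves a (3R)-isoflavan with an (E)-2-borylvinyl group on C6, a benzyl Grignard reagent and an aryl bromide.
- **Enabling feature.** In the chain ring A C6–CH(2,4-dihydroxyphenyl)–CH(OH)–CH2–(4-hydroxyphenyl), the carbinol carbon sits between a benzylic CH2 and a diarylmethine CH. That pattern arises when a benzyl group moves from boron to carbon across a C6–CH=CH–B unit while an aryl group is delivered to the carbon next to ring A.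
- **Earlier cuts.** The vinyl boronate goes back to the C6 bromide, the pyran ring to an O1–C2 etherification, and C3–C4 to the alkylation of a ring B arylacetyl imide with a ring A benzyl bromide.
- **Forward order.** Rings A and B are bought as benzaldehydes and joined at C3–C4; the pyran ring is closed; the two-carbon boronate is placed on C6; the benzyl and resorcinol units are attached in one three-component coupling; oxidation and hydrogenolysis finish.
- **Stereochemistry.** C3 comes from (R)-4-benzyl-2-oxazolidinone. The diarylmethine and carbinol carbons come from the chiral bisphosphine on palladium (alkene face) and the anti addition across the E alkene (relative configuration); the C–B bond is oxidised with retention.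

Key step: step 19

Remark: diol 21 (the mac diol) is taken as a purchasable reagent (otherwise one step from acenaphthenequinone and AlMe3); the sense of induction of (Rp,Rp)-MandyPhos in step 19 is assigned by analogy and would be confirmed on the first run, the antipodal ligand being used if it proves opposite.

## Route

Step 1
Reactants: 1 5-bromo-2,4-dihydroxybenzaldehyde
Product: 2 4-(benzyloxy)-5-bromo-2-hydroxybenzaldehyde
Conditions: BnBr (1.05 equiv), NaHCO3, MeCN, 80 °C
Reagents that add atoms: benzyl bromide BrCc1ccccc1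
Why: Williamson etherification with a weak base should alkylate only the 4-OH, which is the more acidic (para to the formyl group) and is not held in the hydrogen bond that ties the 2-OH to the aldehyde.

Step 2
Reactants: 2 4-(benzyloxy)-5-bromo-2-hydroxybenzaldehyde
Product: 3 4-(benzyloxy)-5-bromo-2-(methoxymethoxy)benzaldehyde
Conditions: MOMCl, i-Pr2NEt, CH2Cl2, 0 °C to reflux
Reagents that add atoms: chloromethyl methyl ether COCCl
Why: O-alkylation with MOMCl (acetal protection) masks the future ring oxygen with a group that can later be removed by acid without touching benzyl ethers or the aryl bromide.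

Step 3
Reactants: 3 4-(benzyloxy)-5-bromo-2-(methoxymethoxy)benzaldehyde
Product: 4 [4-(benzyloxy)-5-bromo-2-(methoxymethoxy)phenyl]methanol
Conditions: NaBH4, MeOH/THF, 0 °C
Reagents that add atoms: none
Why: Borohydride reduction of an aryl aldehyde is chemoselective; the aryl bromide, acetal and ether are inert.

Step 4
Reactants: 4 [4-(benzyloxy)-5-bromo-2-(methoxymethoxy)phenyl]methanol
Product: 5 4-(benzyloxy)-5-bromo-2-(methoxymethoxy)benzyl bromide
Conditions: CBr4, PPh3, CH2Cl2, 0 °C; short filtration, used at once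
Reagents that add atoms: carbon tetrabromide BrC(Br)(Br)Br
Why: The Appel reaction converts the benzylic alcohol to the bromide under neutral conditions that spare the acid-labile MOM acetal; the electron-rich bromide is not stored.

Step 5
Reactants: 6 2-hydroxy-3,4-dimethoxybenzaldehyde
Product: 7 2-(benzyloxy)-3,4-dimethoxybenzaldehyde
Conditions: BnBr, K2CO3, DMF, 60 °C
Reagents that add atoms: benzyl bromide BrCc1ccccc1
Why: Williamson etherification of the only phenol.

Step 6
Reactants: 7 2-(benzyloxy)-3,4-dimethoxybenzaldehyde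
Product: 8 2-(benzyloxy)-3,4-dimethoxy-1-(2-methoxyethenyl)benzene (E/Z mixture)
Conditions: MeOCH2PPh3Cl, KOt-Bu, THF, 0 °C to rt
Reagents that add atoms: (methoxymethyl)triphenylphosphonium chloride COC[P+](c1ccccc1)(c1ccccc1)c1ccccc1.[Cl-]
Why: Wittig methoxymethylenation adds the one carbon needed for the arylacetic acid; the alkene geometry is irrelevant because it is hydrolysed next.

Step 7
Reactants: 8 2-(benzyloxy)-3,4-dimethoxy-1-(2-methoxyethenyl)benzene
Product: 9 2-[2-(benzyloxy)-3,4-dimethoxyphenyl]acetaldehyde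
Conditions: 2 M HCl, THF, 50 °C; crude product carried on
Reagents that add atoms: water O
Why: Acid hydrolysis of the enol ether releases the arylacetaldehyde while the benzyl and methyl ethers are stable to dilute acid.

Step 8
Reactants: 9 2-[2-(benzyloxy)-3,4-dimethoxyphenyl]acetaldehyde
Product: 10 2-[2-(benzyloxy)-3,4-dimethoxyphenyl]acetic acid
Conditions: NaClO2, NaH2PO4, 2-methyl-2-butene, t-BuOH/H2O, rt
Reagents that add atoms: sodium chlorite [Na+].[O-]Cl=O
Why: Pinnick oxidation takes the aldehyde to the acid without attacking the electron-rich ring, since the alkene scavenges the hypochlorite formed.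

Step 9
Reactants: 10 2-[2-(benzyloxy)-3,4-dimethoxyphenyl]acetic acid; 11 (R)-4-benzyl-2-oxazolidinone
Product: 13 (R)-4-benzyl-3-{2-[2-(benzyloxy)-3,4-dimethoxyphenyl]acetyl}oxazolidin-2-one, via mixed pivalic anhydride 12 (not isolated)
Conditions: t-BuCOCl, Et3N, THF, −20 °C; then 11, LiCl, −20 °C to rt
Reagents that add atoms: none
Why: N-acylation of the oxazolidinone through the mixed anhydride under LiCl/Et3N activation avoids a strong base and the ketene-prone acid chloride.

Step 10
Reactants: 13 (R)-4-benzyl-3-{2-[2-(benzyloxy)-3,4-dimethoxyphenyl]acetyl}oxazolidin-2-one; 5 4-(benzyloxy)-5-bromo-2-(methoxymethoxy)benzyl bromide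
Product: 15 (R)-4-benzyl-3-{(2R)-2-[2-(benzyloxy)-3,4-dimethoxyphenyl]-3-[4-(benzyloxy)-5-bromo-2-(methoxymethoxy)phenyl]propanoyl}oxazolidin-2-one, via sodium Z-enolate 14 (not isolated)
Conditions: NaN(SiMe3)2, THF, −78 °C; then 5, −78 to −40 °C; AcOH quench at low temperature
Reagents that add atoms: none
Why: Evans asymmetric alkylation: the chelated sodium Z-enolate is shielded on one face by the C4 benzyl group of the auxiliary, so the benzylic bromide enters from the opposite face and the (R)-auxiliary should give the 2R centre (the future C3).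

Step 11
Reactants: 15 the alkylated imide
Product: 16 (2R)-2-[2-(benzyloxy)-3,4-dimethoxyphenyl]-3-[4-(benzyloxy)-5-bromo-2-(methoxymethoxy)phenyl]propan-1-ol
Conditions: LiBH4, H2O (1 equiv), Et2O/THF, 0 °C
Reagents that add atoms: none
Why: Reductive cleavage of the N-acyl oxazolidinone with LiBH4 gives the primary alcohol and takes the stereocentre out of the epimerisable α-carbonyl position; the aryl bromide and MOM group are inert.

Step 12
Reactants: 16 the MOM-protected primary alcohol
Product: 17 5-(benzyloxy)-2-{(2R)-2-[2-(benzyloxy)-3,4-dimethoxyphenyl]-3-hydroxypropyl}-4-bromophenol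
Conditions: conc. HCl (cat.), MeOH/THF, 50 °C
Reagents that add atoms: none
Why: Acid-catalysed acetal exchange with methanol removes the MOM group selectively, as benzyl and methyl aryl ethers do not react under these conditions.

Step 13
Reactants: 17 the phenol alcohol
Product: 18 (3R)-7-(benzyloxy)-3-[2-(benzyloxy)-3,4-dimethoxyphenyl]-6-bromochromane
Conditions: PPh3, DIAD, THF (dilute), 0 °C to rt
Reagents that add atoms: none
Why: Intramolecular Mitsunobu etherification closes the pyran ring by attack of the phenol on the activated primary carbon (6-exo-tet); the C3 stereocentre is not involved.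

Step 14
Reactants: 18 the 6-bromoisoflavan
Product: 19 (3R)-7-(benzyloxy)-3-[2-(benzyloxy)-3,4-dimethoxyphenyl]-6-[(trimethylsilyl)ethynyl]chromane
Conditions: trimethylsilylacetylene, PdCl2(PhCN)2 (cat.), P(t-Bu)3·HBF4 (cat.), CuI (cat.), i-Pr2NH, dioxane, rt to 50 °C
Reagents that add atoms: trimethylsilylacetylene C#C[Si](C)(C)C
Why: Sonogashira coupling; the bulky electron-rich phosphine is chosen because the bromide is electron-rich and flanked by an ortho alkoxy group.

Step 15
Reactants: 19 the silyl alkyne
Product: 20 (3R)-7-(benzyloxy)-3-[2-(benzyloxy)-3,4-dimethoxyphenyl]-6-ethynylchromane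
Conditions: K2CO3 (cat.), MeOH/THF, rt
Reagents that add atoms: none
Why: Base-catalysed methanolysis of the alkynyl–silicon bond (protodesilylation) frees the terminal alkyne.

Step 16
Reactants: 20 the 6-ethynylisoflavan; 21 cis-1,2-dimethyl-1,2-dihydroacenaphthylene-1,2-diol (mac diol)
Product: 23 (3R)-7-(benzyloxy)-3-[2-(benzyloxy)-3,4-dimethoxyphenyl]-6-[(E)-2-B(mac)-ethenyl]chromane [boron bound to both oxygens of 21], via alkenyl catecholboronate 22 (not isolated)
Conditions: catecholborane, THF, 70 °C; excess borane removed in vacuo; then 21, THF, rt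
Reagents that add atoms: catecholborane B1Oc2ccccc2O1
Why: Syn hydroboration of the terminal alkyne with catecholborane puts boron on the terminal carbon and fixes the E geometry, and the labile catechol ester is then transesterified by the aliphatic cis-diol to the chromatography-stable B(mac) ester.

Step 17
Reactants: 24 4-(benzyloxy)benzyl chloride
Product: 25 4-(benzyloxy)benzylmagnesium chloride (titrated THF solution)
Conditions: Mg turnings (excess), THF, 0 °C, slow addition at high dilution
Reagents that add atoms: magnesium [Mg]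
Why: Grignard formation by magnesium insertion into the benzylic C–Cl bond; cold, dilute, slow addition holds back Wurtz homocoupling.

Step 18
Reactants: 26 4-bromoresorcinol
Product: 27 2,4-bis(benzyloxy)-1-bromobenzene
Conditions: BnBr (2.2 equiv), K2CO3, DMF, 60 °C
Reagents that add atoms: benzyl bromide BrCc1ccccc1
Why: Double Williamson etherification of both phenols.

Step 19
Reactants: 23 the (E)-alkenyl B(mac) boronate; 25 4-(benzyloxy)benzylmagnesium chloride; 27 2,4-bis(benzyloxy)-1-bromobenzene
Product: 29 (3R)-7-(benzyloxy)-3-[2-(benzyloxy)-3,4-dimethoxyphenyl]-6-{(1R,2R)-1-[2,4-bis(benzyloxy)phenyl]-3-[4-(benzyloxy)phenyl]-2-B(mac)-propyl}chromane, via chloromagnesium borate 28 (not isolated)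
Conditions: 25 (1.1 equiv), THF, 0 °C to rt; then 27, Pd(OAc)2 (3 mol%), (Rp,Rp)-MandyPhos {1,1'-bis[bis(4-methoxy-3,5-dimethylphenyl)phosphino]-2,2'-bis[(S)-α-(dimethylamino)benzyl]ferrocene, 3.6 mol%}, NaOSO2CF3 (2 equiv), THF, 60 °C
Reagents that add atoms: none
Why: Grignard reagent 25 adds to the boron of 23 to give the four-coordinate borate 28; zerovalent palladium carrying the bisphosphine inserts into the C–Br bond of 27, the triflate salt removes the halide, and the cationic aryl–palladium species binds the alkene of 28, which triggers a 1,2-shift of the benzyl group from boron to the boron-bearing carbon anti to palladium, after which the benzylic C–Pd bond reductively eliminates with retention to form the diarylmethine. The closest known reaction type is the enantioselective palladium-catalysed conjunctive cross-coupling of β-substituted alkenyl B(mac) ate complexes made from Grignard reagents with aryl bromides and a triflate salt; a β-aryl alkenyl boronate with a benzylic migrating group and an ortho-alkoxy aryl bromide is a demanding member of that class. No ring is closed. The diarylmethine carbon is set by the ligand, which must place palladium on the alkene face that is Si at the carbon next to ring A, and the boron-bearing carbon is tied to it by the anti addition across the E double bond, giving the 1R,2R pair; the remote C3 centre is not expected to interfere. The step needs the metallate shift to outrun direct Suzuki transfer (secured by the hindered mac diol on boron), clean anti diastereospecificity (secured by the E geometry of 23) and reductive elimination faster than β-hydride elimination (favoured by the bidentate ferrocenyl bisphosphine), while the C6 position is already fixed by the bromine bought in 1.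

Step 20
Reactants: 29 the secondary B(mac) boronate
Product: 30 (1R,2R)-1-{(3R)-7-(benzyloxy)-3-[2-(benzyloxy)-3,4-dimethoxyphenyl]chroman-6-yl}-1-[2,4-bis(benzyloxy)phenyl]-3-[4-(benzyloxy)phenyl]propan-2-ol
Conditions: 30% H2O2, 3 M NaOH, THF, 0 °C to rt
Reagents that add atoms: hydrogen peroxide OO
Why: Alkaline peroxide oxidation of the C–B bond proceeds by 1,2-migration of carbon from boron to oxygen with retention, so the boron-bearing centre becomes the 2R carbinol.

Step 21
Reactants: 30 the penta-O-benzyl carbinol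
Product: 31 (3R)-6-[(1R,2R)-1-(2,4-dihydroxyphenyl)-2-hydroxy-3-(4-hydroxyphenyl)propyl]-3-(2-hydroxy-3,4-dimethoxyphenyl)chroman-7-ol (CNP0185256.1)
Conditions: H2 (1 atm), 10% Pd/C, EtOAc/MeOH, rt
Reagents that add atoms: none
Why: Catalytic hydrogenolysis cleaves the five benzyl aryl ethers; the carbinol is not benzylic, and the diarylmethine and the pyran ring carry no benzylic C–O bond, so nothing else is reduced.

## Compound list

1 | 5-bromo-2,4-dihydroxybenzaldehyde | O=Cc1cc(Br)c(O)cc1O | starting material
2 | 4-(benzyloxy)-5-bromo-2-hydroxybenzaldehyde | O=Cc1cc(Br)c(OCc2ccccc2)cc1O | intermediate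
3 | 4-(benzyloxy)-5-bromo-2-(methoxymethoxy)benzaldehyde | O=Cc1cc(Br)c(OCc2ccccc2)cc1OCOC | intermediate
4 | [4-(benzyloxy)-5-bromo-2-(methoxymethoxy)phenyl]methanol | OCc1cc(Br)c(OCc2ccccc2)cc1OCOC | intermediate
5 | 4-(benzyloxy)-5-bromo-2-(methoxymethoxy)benzyl bromide | BrCc1cc(Br)c(OCc2ccccc2)cc1OCOC | intermediate
6 | 2-hydroxy-3,4-dimethoxybenzaldehyde | COc1ccc(C=O)c(O)c1OC | starting material
7 | 2-(benzyloxy)-3,4-dimethoxybenzaldehyde | COc1ccc(C=O)c(OCc2ccccc2)c1OC | intermediate
8 | 2-(benzyloxy)-3,4-dimethoxy-1-(2-methoxyethenyl)benzene, E/Z mixture | COC=Cc1ccc(OC)c(OC)c1OCc1ccccc1 | intermediate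
9 | 2-[2-(benzyloxy)-3,4-dimethoxyphenyl]acetaldehyde | COc1ccc(CC=O)c(OCc2ccccc2)c1OC | intermediate
10 | 2-[2-(benzyloxy)-3,4-dimethoxyphenyl]acetic acid | COc1ccc(CC(=O)O)c(OCc2ccccc2)c1OC | intermediate
11 | (R)-4-benzyl-2-oxazolidinone | O=C1OC[C@@H](Cc2ccccc2)N1 | starting material
12 | mixed anhydride of acid 10 with pivalic acid | COc1ccc(CC(=O)OC(=O)C(C)(C)C)c(OCc2ccccc2)c1OC | intermediate
13 | (R)-4-benzyl-3-{2-[2-(benzyloxy)-3,4-dimethoxyphenyl]acetyl}oxazolidin-2-one | COc1ccc(CC(=O)N2C(=O)OC[C@H]2Cc2ccccc2)c(OCc2ccccc2)c1OC | intermediate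
14 | sodium (Z)-enolate of imide 13 | COc1ccc(/C=C(\[O-])N2C(=O)OC[C@H]2Cc2ccccc2)c(OCc2ccccc2)c1OC.[Na+] | intermediate
15 | (R)-4-benzyl-3-{(2R)-2-[2-(benzyloxy)-3,4-dimethoxyphenyl]-3-[4-(benzyloxy)-5-bromo-2-(methoxymethoxy)phenyl]propanoyl}oxazolidin-2-one | COc1ccc([C@@H](Cc2cc(Br)c(OCc3ccccc3)cc2OCOC)C(=O)N2C(=O)OC[C@H]2Cc2ccccc2)c(OCc2ccccc2)c1OC | intermediate
16 | (2R)-2-[2-(benzyloxy)-3,4-dimethoxyphenyl]-3-[4-(benzyloxy)-5-bromo-2-(methoxymethoxy)phenyl]propan-1-ol | COc1ccc([C@@H](Cc2cc(Br)c(OCc3ccccc3)cc2OCOC)CO)c(OCc2ccccc2)c1OC | intermediate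
17 | 5-(benzyloxy)-2-{(2R)-2-[2-(benzyloxy)-3,4-dimethoxyphenyl]-3-hydroxypropyl}-4-bromophenol | COc1ccc([C@@H](Cc2cc(Br)c(OCc3ccccc3)cc2O)CO)c(OCc2ccccc2)c1OC | intermediate
18 | (3R)-7-(benzyloxy)-3-[2-(benzyloxy)-3,4-dimethoxyphenyl]-6-bromochromane | COc1ccc([C@@H]2COc3cc(OCc4ccccc4)c(Br)cc3C2)c(OCc2ccccc2)c1OC | intermediate
19 | (3R)-7-(benzyloxy)-3-[2-(benzyloxy)-3,4-dimethoxyphenyl]-6-[(trimethylsilyl)ethynyl]chromane | COc1ccc([C@@H]2COc3cc(OCc4ccccc4)c(C#C[Si](C)(C)C)cc3C2)c(OCc2ccccc2)c1OC | intermediate
20 | (3R)-7-(benzyloxy)-3-[2-(benzyloxy)-3,4-dimethoxyphenyl]-6-ethynylchromane | COc1ccc([C@@H]2COc3cc(OCc4ccccc4)c(C#C)cc3C2)c(OCc2ccccc2)c1OC | intermediate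
21 | cis-1,2-dimethyl-1,2-dihydroacenaphthylene-1,2-diol (mac diol, meso) | O[C@]1(C)c2cccc3cccc(c23)[C@]1(C)O | starting material
22 | 2-[(E)-2-{(3R)-7-(benzyloxy)-3-[2-(benzyloxy)-3,4-dimethoxyphenyl]chroman-6-yl}ethenyl]-1,3,2-benzodioxaborole | COc1ccc([C@@H]2COc3cc(OCc4ccccc4)c(/C=C/B4Oc5ccccc5O4)cc3C2)c(OCc2ccccc2)c1OC | intermediate
23 | (E)-alkenyl B(mac) boronate: boronic ester of diol 21 with the (E)-2-(isoflavan-6-yl)ethenyl group | COc1ccc([C@@H]2COc3cc(OCc4ccccc4)c(/C=C/B4O[C@]5(C)c6cccc7cccc(c67)[C@]5(C)O4)cc3C2)c(OCc2ccccc2)c1OC | intermediate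
24 | 4-(benzyloxy)benzyl chloride | ClCc1ccc(OCc2ccccc2)cc1 | starting material
25 | 4-(benzyloxy)benzylmagnesium chloride | Cl[Mg]Cc1ccc(OCc2ccccc2)cc1 | intermediate
26 | 4-bromoresorcinol | Oc1ccc(Br)c(O)c1 | starting material
27 | 2,4-bis(benzyloxy)-1-bromobenzene | Brc1ccc(OCc2ccccc2)cc1OCc1ccccc1 | intermediate
28 | chloromagnesium [4-(benzyloxy)benzyl][(E)-2-(isoflavan-6-yl)ethenyl]borate of diol 21 (configuration at boron not defined) | COc1ccc([C@@H]2COc3cc(OCc4ccccc4)c(/C=C/[B-]4(Cc5ccc(OCc6ccccc6)cc5)O[C@]5(C)c6cccc7cccc(c67)[C@]5(C)O4)cc3C2)c(OCc2ccccc2)c1OC.[Mg+]Cl | intermediate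
29 | (1R,2R) secondary B(mac) boronate: 1-(isoflavan-6-yl)-1-[2,4-bis(benzyloxy)phenyl]-3-[4-(benzyloxy)phenyl]propan-2-yl boronic ester of diol 21 | COc1ccc([C@@H]2COc3cc(OCc4ccccc4)c([C@@H](c4ccc(OCc5ccccc5)cc4OCc4ccccc4)[C@H](B4O[C@]5(C)c6cccc7cccc(c67)[C@]5(C)O4)Cc4ccc(OCc5ccccc5)cc4)cc3C2)c(OCc2ccccc2)c1OC | intermediate
30 | (1R,2R)-1-{(3R)-7-(benzyloxy)-3-[2-(benzyloxy)-3,4-dimethoxyphenyl]chroman-6-yl}-1-[2,4-bis(benzyloxy)phenyl]-3-[4-(benzyloxy)phenyl]propan-2-ol | COc1ccc([C@@H]2COc3cc(OCc4ccccc4)c([C@@H](c4ccc(OCc5ccccc5)cc4OCc4ccccc4)[C@H](O)Cc4ccc(OCc5ccccc5)cc4)cc3C2)c(OCc2ccccc2)c1OC | intermediate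
31 | (3R)-6-[(1R,2R)-1-(2,4-dihydroxyphenyl)-2-hydroxy-3-(4-hydroxyphenyl)propyl]-3-(2-hydroxy-3,4-dimethoxyphenyl)chroman-7-ol | COc1ccc([C@@H]2COc3cc(O)c([C@@H](c4ccc(O)cc4O)[C@H](O)Cc4ccc(O)cc4)cc3C2)c(O)c1OC | target

## Step count and risks

Total: 21 steps. Longest linear sequence: 15 steps (from aldehyde 6: steps 5 to 16, then 19 to 21).

**Step 19 (three-component coupling).** The benzylic palladium intermediate may undergo β-hydride elimination, the alkenyl group may transfer directly to palladium (Suzuki pathway) faster than the metallate shift, or the ligand may discriminate poorly between the faces of this hindered, electron-rich styrenyl borate. The fallback keeps the three fragments but forms the two bonds in separate operations. It sets out from the catechol boronate 22, made from 20 as in step 16 and used before the diol exchange. Suzuki–Miyaura coupling with benzyl chloride 24 (Pd(PPh3)4, aqueous K3PO4, THF, 65 °C) should give (3R)-7-(benzyloxy)-3-[2-(benzyloxy)-3,4-dimethoxyphenyl]-6-[(E)-3-(4-benzyloxyphenyl)prop-1-enyl]chromane F1. A copper/palladium dual-catalysed syn-arylboration of F1 with bromide 27 and bis(pinacolato)diboron (a chiral N-heterocyclic carbene copper chloride (NHC)CuCl, Pd(OAc)2/RuPhos, NaOt-Bu, toluene/THF) should put boron on the homobenzylic carbon and, after stereoretentive transfer from copper to aryl–palladium, the resorcinol ring on the carbon next to ring A, giving the (1R,2R) pinacol boronate F2. Syn addition across this E alkene leads to the same relative configuration as anti addition across 23, because the benzyl carbon and the boron have exchanged roles. Oxidation of F2 with H2O2/NaOH comes back to the route at carbinol 30.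

**Step 10 (auxiliary-controlled alkylation).** The electron-rich benzylic bromide may ionise and self-condense before it is alkylated, the hindered aryl-substituted enolate may react slowly, and the acidic benzylic α-centre may epimerise on warming. The fallback avoids the benzylic halide and sets out from aldehyde 3 and acid 10. A Perkin-type condensation (Ac2O, Et3N, 110 °C) should give (E)-2-[2-(benzyloxy)-3,4-dimethoxyphenyl]-3-[4-(benzyloxy)-5-bromo-2-(methoxymethoxy)phenyl]acrylic acid F3. Enantioselective hydrogenation of this α-aryl cinnamic acid with a cationic iridium spiro phosphine–oxazoline catalyst, [Ir(cod)(SIPHOX)]BArF (H2, Et3N, MeOH; ligand antipode chosen for the R acid), should give (2R)-2-[2-(benzyloxy)-3,4-dimethoxyphenyl]-3-[4-(benzyloxy)-5-bromo-2-(methoxymethoxy)phenyl]propanoic acid F4. Reduction with BH3·SMe2 in THF comes back to the route at alcohol 16.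

**Step 16 (hydroboration and ligand exchange).** Hydroboration of the ortho-alkoxy arylalkyne may be incomplete or poorly regioselective, and the boronate may protodeboronate or exchange incompletely when the catechol is replaced by the hindered tertiary diol. The fallback installs the vinyl boron unit directly on the bromide and sets out from 18. A Heck reaction with vinylboronic acid MIDA ester (Pd(OAc)2, P(o-tol)3, Et3N, MeCN, 80 °C) should give the (E)-2-(isoflavan-6-yl)ethenyl MIDA boronate F5. Mild hydrolysis (1 M NaOH, THF, rt) should release the (E)-2-(isoflavan-6-yl)ethenylboronic acid F6, and condensation with diol 21 (MgSO4, CH2Cl2, rt) comes back to the route at boronate 23.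

## Further compounds

F1 | step 19 | (3R)-7-(benzyloxy)-3-[2-(benzyloxy)-3,4-dimethoxyphenyl]-6-[(E)-3-(4-benzyloxyphenyl)prop-1-enyl]chromane | COc1ccc([C@@H]2COc3cc(OCc4ccccc4)c(/C=C/Cc4ccc(OCc5ccccc5)cc4)cc3C2)c(OCc2ccccc2)c1OC
F2 | step 19 | (1R,2R) pinacol boronate corresponding to 29 | COc1ccc([C@@H]2COc3cc(OCc4ccccc4)c([C@@H](c4ccc(OCc5ccccc5)cc4OCc4ccccc4)[C@H](B4OC(C)(C)C(C)(C)O4)Cc4ccc(OCc5ccccc5)cc4)cc3C2)c(OCc2ccccc2)c1OC
F3 | step 10 | (E)-2-[2-(benzyloxy)-3,4-dimethoxyphenyl]-3-[4-(benzyloxy)-5-bromo-2-(methoxymethoxy)phenyl]acrylic acid | OC(=O)/C(=C/c1cc(Br)c(OCc2ccccc2)cc1OCOC)c1ccc(OC)c(OC)c1OCc1ccccc1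
F4 | step 10 | (2R)-2-[2-(benzyloxy)-3,4-dimethoxyphenyl]-3-[4-(benzyloxy)-5-bromo-2-(methoxymethoxy)phenyl]propanoic acid | COc1ccc([C@@H](Cc2cc(Br)c(OCc3ccccc3)cc2OCOC)C(=O)O)c(OCc2ccccc2)c1OC
F5 | step 16 | (E)-2-{(3R)-7-(benzyloxy)-3-[2-(benzyloxy)-3,4-dimethoxyphenyl]chroman-6-yl}ethenyl MIDA boronate | COc1ccc([C@@H]2COc3cc(OCc4ccccc4)c(/C=C/[B-]45OC(=O)C[N+]4(C)CC(=O)O5)cc3C2)c(OCc2ccccc2)c1OC
F6 | step 16 | (E)-2-{(3R)-7-(benzyloxy)-3-[2-(benzyloxy)-3,4-dimethoxyphenyl]chroman-6-yl}ethenylboronic acid | COc1ccc([C@@H]2COc3cc(OCc4ccccc4)c(/C=C/B(O)O)cc3C2)c(OCc2ccccc2)c1OC
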